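A direct plan would O-alkylate 2,4-dibromophenol with 2-chlorocyclohexanone to 2-(2,4-dibromophenoxy)cyclohexan-1-one A1, aromatise the ketone ring by α,α'-dibromination and double dehydrobromination to 2-(2,4-dibromophenoxy)phenol A2, and brominate that phenol three times in the same pot through 2,4-dibromo-6-(2,4-dibromophenoxy)phenol A3 to the target.
Its weakest steps would be:
- the aromatisation, because the α-bromo-α-aryloxy ketone could ionise, shed the aryloxy group or hydrolyse instead of losing HBr;
- the last bromination, because it would have to enter C3 between two bromines and meta to the hydroxyl while C5 and the second ring stay open;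
- the one-pot bromine bookkeeping, because under- and over-brominated ethers would be hard to separate.

**Strategy.** The route reads ring A as the 1,2-adduct of an aryne. Both the C6–O(aryl) and the C1–OH bond are disconnected, leading back to unsymmetrical 3,4,5-tribromobenzyne (made from symmetric 3,4,5-tribromophenol), 2,4-dibromophenoxide and a boron electrophile as masked hydroxyl. In one operation the flanking bromine (C2 of the target) should send the phenoxide to the remote aryne carbon and boron, later oxygen, to the carbon beside it. The ether bond and the neighbouring hydroxyl would thus arise together, with their positions relative to the three contiguous bromines fixed. All five bromines come in with the two phenol building blocks, so nothing is aromatised and no bromination has to find C3.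

Key step: step 3

Remark: ring A is the phenol ring, numbered C1 (OH), C2 to C4 (Br), C5 (H), C6 (aryloxy); ring B is the 2,4-dibromophenyl ring. 3,4,5-Tribromophenol is assumed to be a purchasable bromophenol.

Step 1
Reactants: 1 3,4,5-tribromophenol; 2 N-iodosuccinimide
Product: 3 3,4,5-tribromo-2-iodophenol
Conditions: NIS (0.95 equiv), TsOH·H2O (10 mol%), MeCN, 0 °C to rt
Reagents that add atoms: N-iodosuccinimide (compound 2), O=C1CCC(=O)N1I
Why: Electrophilic aromatic iodination ortho to the hydroxyl should give a single mono-iodide, because the para position is blocked by bromine and the two ortho positions are equivalent by symmetry, and a slight deficit of NIS should hold back the second iodination.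

Step 2
Reactants: 3 3,4,5-tribromo-2-iodophenol; 4 hexamethyldisilazane; 5 trifluoromethanesulfonic anhydride
Product: 8 3,4,5-tribromo-2-(trimethylsilyl)phenyl trifluoromethanesulfonate, via (3,4,5-tribromo-2-iodophenoxy)trimethylsilane 6 (not isolated), via lithium 3,4,5-tribromo-2-(trimethylsilyl)phenolate 7 (not isolated)
Conditions: HMDS (1.0 equiv), THF, reflux, then evaporate; n-BuLi (1.05 equiv), THF, −100 °C; Tf2O (1.2 equiv), −100 °C to rt
Reagents that add atoms: hexamethyldisilazane (compound 4), C[Si](C)(C)N[Si](C)(C)C; trifluoromethanesulfonic anhydride (compound 5), O=S(=O)(OS(=O)(=O)C(F)(F)F)C(F)(F)F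
Why: O-silylation, iodine–lithium exchange (faster than bromine–lithium exchange at −100 °C) and a retro-Brook rearrangement (1,3 shift of silicon from oxygen to the lithiated carbon, which should outrun loss of LiBr) should give phenolate 7, whose O-triflation completes the standard one-pot entry to 2-silylaryl triflates.

Step 3
Reactants: 8 3,4,5-tribromo-2-(trimethylsilyl)phenyl trifluoromethanesulfonate; 9 2,4-dibromophenol; 10 pinacolborane; 11 hydrogen peroxide
Product: 15 2,3,4-tribromo-6-(2,4-dibromophenoxy)phenol, via 2-(2,4-dibromophenoxy)-4,4,5,5-tetramethyl-1,3,2-dioxaborolane 12 (not isolated), via 3,4,5-tribromobenzyne 13 (not isolated), via 2-[2,3,4-tribromo-6-(2,4-dibromophenoxy)phenyl]-4,4,5,5-tetramethyl-1,3,2-dioxaborolane 14 (not isolated)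
Conditions: 9 (1.5 equiv), HBpin (1.6 equiv), THF, rt to 50 °C, −H2, then evaporate; then 8 (1.0 equiv), KF (2.5 equiv), 18-crown-6 (2.5 equiv), THF, 0 °C to rt; then 30% aq H2O2, aq NaHCO3, 0 °C
Reagents that add atoms: hydrogen peroxide (compound 11), OO
Why: Proposed new method: dehydrocoupling of 9 with pinacolborane should give aryl borate 12; fluoride should then strip the silyl group from 8 so that the anion expels triflate to give aryne 13, and should also open the B–O bond of 12 to release 2,4-dibromophenoxide; the phenoxide should add to the aryne carbon remote from the flanking bromine (the former triflate carbon, C6 of the target), and the carbanion formed beside the C–Br bond (C1 of the target) should be captured by the boron of 12 or of FBpin, which frees the next phenoxide, so that the net change is insertion of the aryne into the O–B bond to give 14. The closest known reaction types are the fluoride-induced insertions of arynes from 2-silylaryl triflates into N–Si and S–Sn bonds, the three-component couplings of arynes with a nucleophile and carbon dioxide, and the in situ borate trapping of short-lived ortho-haloaryl anions. No ring is closed and no stereocentre is formed. The step needs regioselection between the two aryne carbons: the flanking bromine distorts the triple bond so that the remote carbon is the more electrophilic and stabilises the adjacent carbanion inductively, the remote carbon is also the less hindered, and the other two bromines are meta and para to either possible carbanion and cancel. It also needs boron capture to outrun protonation and loss of bromide from the ortho-bromoaryl anion, for which the aprotic medium and the excess of electrophilic boron are chosen. Buffered hydrogen peroxide should then convert the C–B bond of 14 into the C1 hydroxyl at the same carbon, and the five C–Br bonds should survive because no transition metal or strong reductant is present.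

**Compound list**
1 | 3,4,5-tribromophenol | Oc1cc(Br)c(Br)c(Br)c1 | starting material
2 | N-iodosuccinimide | O=C1CCC(=O)N1I | starting material
3 | 3,4,5-tribromo-2-iodophenol | Oc1cc(Br)c(Br)c(Br)c1I | intermediate
4 | hexamethyldisilazane | C[Si](C)(C)N[Si](C)(C)C | starting material
5 | trifluoromethanesulfonic anhydride | O=S(=O)(OS(=O)(=O)C(F)(F)F)C(F)(F)F | starting material
6 | (3,4,5-tribromo-2-iodophenoxy)trimethylsilane (not isolated) | C[Si](C)(C)Oc1cc(Br)c(Br)c(Br)c1I | intermediate
7 | lithium 3,4,5-tribromo-2-(trimethylsilyl)phenolate (not isolated) | [Li+].[O-]c1cc(Br)c(Br)c(Br)c1[Si](C)(C)C | intermediate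
8 | 3,4,5-tribromo-2-(trimethylsilyl)phenyl trifluoromethanesulfonate | C[Si](C)(C)c1c(OS(=O)(=O)C(F)(F)F)cc(Br)c(Br)c1Br | intermediate
9 | 2,4-dibromophenol | Oc1ccc(Br)cc1Br | starting material
10 | pinacolborane (4,4,5,5-tetramethyl-1,3,2-dioxaborolane) | CC1(C)OBOC1(C)C | starting material
11 | hydrogen peroxide | OO | starting material
12 | 2-(2,4-dibromophenoxy)-4,4,5,5-tetramethyl-1,3,2-dioxaborolane (not isolated) | CC1(C)OB(Oc2ccc(Br)cc2Br)OC1(C)C | intermediate
13 | 3,4,5-tribromobenzyne (not isolated) | BrC1=C(Br)C(Br)=CC#C1 | intermediate
14 | 2-[2,3,4-tribromo-6-(2,4-dibromophenoxy)phenyl]-4,4,5,5-tetramethyl-1,3,2-dioxaborolane (not isolated) | CC1(C)OB(OC1(C)C)c1c(Oc2ccc(Br)cc2Br)cc(Br)c(Br)c1Br | intermediate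
15 | 2,3,4-tribromo-6-(2,4-dibromophenoxy)phenol | Oc1c(Oc2ccc(Br)cc2Br)cc(Br)c(Br)c1Br | target

Total step count: 3. Longest linear sequence: 3 (1 → 3 → 8 → 15).

**Steps most likely to fail**

1. Step 3 (proposed new method). Fluoride may be tied up by boron so that the aryne forms slowly; the aryl anion may be protonated or lose bromide before boron reaches it; some phenoxide may add at the carbon beside the bromine. The fallback uses known chemistry and makes the two C–O bonds one after the other. It sets out from 3, whose phenoxide (t-BuOK, THF, rt to 40 °C) would be O-arylated with bis(2,4-dibromophenyl)iodonium trifluoromethanesulfonate F1, itself made from 2,4-dibromo-1-iodobenzene and 1,3-dibromobenzene with mCPBA and TfOH, to give 1,2,3-tribromo-5-(2,4-dibromophenoxy)-4-iodobenzene F2. Iodine–magnesium exchange of F2 (i-PrMgCl·LiCl, THF, −78 °C) and quenching with 2-isopropoxy-4,4,5,5-tetramethyl-1,3,2-dioxaborolane would come back to the route at 14, which is oxidised to 15 as in step 3.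

2. Step 2. Bromine–lithium exchange may compete with iodine–lithium exchange, and the ortho-bromo aryllithium may lose LiBr before the silyl shift. The fallback replaces halogen–metal exchange by deprotonation and sets out from 1. Et2NCOCl with K2CO3 in MeCN would give 3,4,5-tribromophenyl N,N-diethylcarbamate F3. LiN(i-Pr)2 with Me3SiCl present from the start (THF, −78 °C) would silylate the position between the carbamate and bromine to give 3,4,5-tribromo-2-(trimethylsilyl)phenyl N,N-diethylcarbamate F4. Reductive cleavage with Cp2Zr(H)Cl (THF, rt) would give 3,4,5-tribromo-2-(trimethylsilyl)phenol F5, and Tf2O with pyridine in CH2Cl2 at 0 °C would come back to the route at 8.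

3. Step 1. Iodination may run on to both equivalent ortho positions, or stall on the deactivated ring. The fallback fixes mono-substitution by directed metalation and sets out from 1. MOMCl with i-Pr2NEt in CH2Cl2 would give 1,2,3-tribromo-5-(methoxymethoxy)benzene F6. Magnesiation between the acetal oxygen and bromine with TMPMgCl·LiCl (THF, −40 °C) and quenching with I2 would give 1,2,3-tribromo-4-iodo-5-(methoxymethoxy)benzene F7. HCl in MeOH would remove the acetal and come back to the route at 3.

**Further compounds**
F1 | step 3 | bis(2,4-dibromophenyl)iodonium trifluoromethanesulfonate | [O-]S(=O)(=O)C(F)(F)F.Brc1ccc([I+]c2ccc(Br)cc2Br)c(Br)c1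
F2 | step 3 | 1,2,3-tribromo-5-(2,4-dibromophenoxy)-4-iodobenzene | Ic1c(Oc2ccc(Br)cc2Br)cc(Br)c(Br)c1Br
F3 | step 2 | 3,4,5-tribromophenyl N,N-diethylcarbamate | CCN(CC)C(=O)Oc1cc(Br)c(Br)c(Br)c1
F4 | step 2 | 3,4,5-tribromo-2-(trimethylsilyl)phenyl N,N-diethylcarbamate | CCN(CC)C(=O)Oc1cc(Br)c(Br)c(Br)c1[Si](C)(C)C
F5 | step 2 | 3,4,5-tribromo-2-(trimethylsilyl)phenol | Oc1cc(Br)c(Br)c(Br)c1[Si](C)(C)C
F6 | step 1 | 1,2,3-tribromo-5-(methoxymethoxy)benzene | COCOc1cc(Br)c(Br)c(Br)c1
F7 | step 1 | 1,2,3-tribromo-4-iodo-5-(methoxymethoxy)benzene | COCOc1cc(Br)c(Br)c(Br)c1I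
A1 | direct plan | 2-(2,4-dibromophenoxy)cyclohexan-1-one (racemic) | O=C1CCCCC1Oc1ccc(Br)cc1Br
A2 | direct plan | 2-(2,4-dibromophenoxy)phenol | Oc1ccccc1Oc1ccc(Br)cc1Br
A3 | direct plan | 2,4-dibromo-6-(2,4-dibromophenoxy)phenol | Oc1c(Br)cc(Br)cc1Oc1ccc(Br)cc1Br
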